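## Retrosynthetic overview
- The (2S)-flavanone core and its only stereocenter come intact from commercial natural (S)-naringenin, so no ring is built. The route is a B-ring edit, and the new C–C bond is formed by a [3,3] sigmatropic (aromatic Claisen) rearrangement.
- The (E)-CH=CH–C(CH3)2OH chain comes from a Heck reaction of an aryl iodide with 2-methylbut-3-en-2-ol.
- The prenyl group comes from cross-metathesis of an allyl arene with 2-methyl-2-butene. The allyl group comes from Claisen rearrangement of the 4'-O-allyl ether, which is forced to the ortho position opposite the iodine.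
- The iodine comes from ortho-iodination of the 4'-phenol. The A-ring 7-OH is masked as its MOM ether to direct that iodination, then released last.

Assumptions (stated once):
- (2S)-Naringenin is commercially available as a single enantiomer.
- Target numbering 3'/5' is interchangeable because the B ring is symmetric about C1'–C4'.
- The C2 configuration of 5-hydroxyflavanones survives brief, mild base and neutral heating.

## Route

**Step 1**
Reactants: 1 (2S)-naringenin; 2 chloromethyl methyl ether (MOMCl)
Product: 3 (2S)-7-O-MOM-naringenin
Conditions: MOMCl (1.05 equiv), K2CO3, acetone, 0 °C → rt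
Reagents that add atoms: MOMCl, COCCl
Why: The 7-OH is the most acidic phenol (pKa ~7) and the 5-OH is chelated to the C4 carbonyl, so 1 equiv of electrophile under mild base alkylates 7-O selectively (Williamson-type etherification). C2 is untouched.

**Step 2**
Reactants: 3 (2S)-7-O-MOM-naringenin; 4 iodine
Product: 5 (2S)-3'-iodo-7-O-MOM-naringenin
Conditions: I2 (1.0 equiv), NaHCO3, THF/H2O, 0 °C
Reagents that add atoms: I2, II
Why: Through the 4'-phenoxide the B ring is far more nucleophilic than the neutral, carbonyl-deactivated A ring, so iodination goes ortho to the 4'-O. One equivalent of I2 limits diiodination (electrophilic aromatic iodination). Any 3',5'-diiodide is removed by chromatography.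

**Step 3**
Reactants: 5 (2S)-3'-iodo-7-O-MOM-naringenin; 6 allyl bromide
Product: 7 (2S)-4'-O-allyl-3'-iodo-7-O-MOM-naringenin
Conditions: allyl bromide (1.5 equiv), K2CO3, acetone, 40 °C
Reagents that add atoms: allyl bromide, C=CCBr
Why: The iodine-acidified 4'-phenol is alkylated under mild conditions while the chelated 5-OH is inert (Williamson etherification).

**Step 4 (key step)**
Reactants: 7 (2S)-4'-O-allyl-3'-iodo-7-O-MOM-naringenin
Product: 8 (2S)-5'-allyl-3'-iodo-4'-hydroxy-7-O-MOM-flavanone (i.e. 3'-allyl-5'-iodo-4'-hydroxy, with the 7-OMOM and 5-OH A ring)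
Conditions: 1,2-dichlorobenzene, 190 °C (microwave), 30–60 min
Reagents that add atoms: none
Why: Aromatic Claisen [3,3]-sigmatropic rearrangement through a chair-like six-membered transition state delivers the allyl group to the only free ortho carbon, which sets the 3'-iodo/5'-allyl pattern with complete regiocontrol. The C2 stereocenter is not involved and the medium is neutral.

**Step 5**
Reactants: 8 phenol from Step 4; 9 iodomethane
Product: 10 (2S)-5'-allyl-3'-iodo-4'-methoxy-7-O-MOM-flavanone
Conditions: MeI (3 equiv), K2CO3, acetone, rt
Reagents that add atoms: MeI, CI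
Why: The iodine-acidified, hindered phenol is O-methylated (Williamson) while the chelated 5-OH is untouched, giving the 4'-OMe of the target.

**Step 6**
Reactants: 10 allyl arene; 11 2-methyl-2-butene
Product: 12 (2S)-3'-iodo-4'-methoxy-5'-prenyl-7-O-MOM-flavanone
Conditions: 2-methyl-2-butene (20 equiv), Hoveda–Grubbs II (5 mol%), CH2Cl2, 40 °C, sealed tube
Reagents that add atoms: 2-methyl-2-butene, CC=C(C)C
Why: Olefin cross-metathesis of the terminal allyl alkene with excess 2-methyl-2-butene converts ArCH2CH=CH2 into ArCH2CH=C(CH3)2 (propene is lost). Aryl iodide, free 5-OH and ketone are tolerated.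

**Step 7**
Reactants: 12 aryl iodide; 13 2-methylbut-3-en-2-ol
Product: 14 (2S)-7-O-MOM-protected target, (E)-3'-(3-hydroxy-3-methylbut-1-enyl)-4'-methoxy-5'-prenyl-flavanone
Conditions: 2-methylbut-3-en-2-ol (5 equiv), Pd(OAc)2 (5 mol%), n-Bu4NCl, NaHCO3, DMF, 70 °C
Reagents that add atoms: 2-methylbut-3-en-2-ol, C=CC(C)(C)O
Why: In the Mizoroki–Heck reaction the aryl adds to the terminal CH2 and the carbinol carbon has no β-H, so only benzylic β-hydride elimination is possible, giving the (E)-allylic alcohol. The trisubstituted prenyl alkene is unreactive, and weak inorganic base protects C2.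

**Step 8**
Reactants: 14 MOM-protected flavanone
Product: 15 target, (2S)-5,7-dihydroxy-4'-methoxy-3'-[(E)-3-hydroxy-3-methylbut-1-enyl]-5'-prenylflavanone
Conditions: TMSOTf, 2,2'-bipyridyl, CH3CN, 0 °C → rt; then H2O
Reagents that add atoms: none (the MOM group is lost)
Why: The TMSOTf/bipyridine system cleaves aryl MOM ethers under non-acidic, buffered conditions, so the tertiary allylic alcohol and prenyl alkene survive, and any O-TMS ether is hydrolysed on aqueous work-up. C2 is untouched, so (S) is retained.

## Checks performed
- **Structure:** The final B ring is C1' (flavanone C2), C3' (CH=CH–C(CH3)2OH), C4' (OMe), C5' (prenyl). The A ring is 5,7-diOH and the chromanone is unchanged, matching the target SMILES.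
- **Formulas:** 1 C15H12O5 → 3 C17H16O6 → 5 C17H15IO6 → 7 C20H19IO6 → 8 (isomer of 7) → 10 C21H21IO6 → 12 C23H25IO6 → 14 C28H34O7 → 15 C26H30O6 (target, 30 H counted).
- **Stereochemistry:** C2 is never a reaction center. The SMILES pattern `Ar–[C@@H]2CC(=O)…O2` with aryl listed first gives (S), the same as in the target.

## Compound list
1 | (2S)-naringenin | Oc1ccc([C@@H]2CC(=O)c3c(O)cc(O)cc3O2)cc1 | starting material
2 | chloromethyl methyl ether | COCCl | starting material
3 | (2S)-7-O-MOM-naringenin | Oc1ccc([C@@H]2CC(=O)c3c(O)cc(OCOC)cc3O2)cc1 | intermediate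
4 | iodine | II | starting material
5 | (2S)-3'-iodo-7-O-MOM-naringenin | Oc1ccc([C@@H]2CC(=O)c3c(O)cc(OCOC)cc3O2)cc1I | intermediate
6 | allyl bromide | C=CCBr | starting material
7 | (2S)-4'-O-allyl-3'-iodo-7-O-MOM-naringenin | C=CCOc1ccc([C@@H]2CC(=O)c3c(O)cc(OCOC)cc3O2)cc1I | intermediate
8 | (2S)-3'-allyl-5'-iodo-4'-hydroxy-7-O-MOM-flavanone | Oc1c(CC=C)cc([C@@H]2CC(=O)c3c(O)cc(OCOC)cc3O2)cc1I | intermediate
9 | iodomethane | CI | starting material
10 | (2S)-3'-allyl-5'-iodo-4'-methoxy-7-O-MOM-flavanone | COc1c(CC=C)cc([C@@H]2CC(=O)c3c(O)cc(OCOC)cc3O2)cc1I | intermediate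
11 | 2-methyl-2-butene | CC=C(C)C | starting material
12 | (2S)-3'-iodo-4'-methoxy-5'-prenyl-7-O-MOM-flavanone | COc1c(CC=C(C)C)cc([C@@H]2CC(=O)c3c(O)cc(OCOC)cc3O2)cc1I | intermediate
13 | 2-methylbut-3-en-2-ol | C=CC(C)(C)O | starting material
14 | (2S)-7-O-MOM-protected target | COc1c(/C=C/C(C)(C)O)cc([C@@H]2CC(=O)c3c(O)cc(OCOC)cc3O2)cc1CC=C(C)C | intermediate
15 | target, (2S)-5,7-dihydroxy-3'-[(E)-3-hydroxy-3-methylbut-1-enyl]-4'-methoxy-5'-prenylflavanone | COc1c(/C=C/C(C)(C)O)cc([C@@H]2CC(=O)c3c(O)cc(O)cc3O2)cc1CC=C(C)C | target

## Totals
Total steps: 8. Longest linear sequence: 8 (fully linear from 1).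

## Three steps most likely to fail
1. **Step 4 (thermal Claisen at ~190 °C).** Risks are partial racemization by retro-oxa-Michael ring opening, decomposition, or loss of iodine.
   - Fallback: make the 5'-allyl group by cross-coupling. Di-iodinate the 4'-phenol, methylate, and do a mono Stille coupling with allyltributylstannane at 60–80 °C, at the cost of statistical mono-selectivity.
2. **Step 2 (regioselective mono-iodination).** Risks are A-ring iodination at C6/C8 and 3',5'-diiodination.
   - Fallback: replace iodination with phenoxide-directed ortho-formylation (MgCl2, Et3N, paraformaldehyde) to give the 3'-CHO. After Claisen, methylation and cross-metathesis, convert the aldehyde to the (E)-allylic alcohol by Julia–Kocienski olefination with a 2-hydroxy-2-methylpropyl heteroaryl sulfone.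
3. **Step 6 (allyl → prenyl cross-metathesis).** Risks are alkene isomerization to the propenyl arene and incomplete conversion.
   - Fallback: swap Steps 3 and 6 for a route that gives the prenyl group directly from a 1,1-dimethylallyl ether. Use CuCl-mediated etherification of the 4'-phenol with 3-chloro-3-methylbut-1-yne, Lindlar semihydrogenation, then Claisen rearrangement, which delivers the normal prenyl group at the free ortho carbon.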